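The ratio I followed was Z present per L charged, which I called the standing turnovers N, a turnover number counted on what still stands in the flask. Here substrate E becomes product Z on catalyst L.

| setting | beta | eta | theta | flask |
|---|---|---|---|---|
| E | 0.13 M | 0.29 M | 0.19 M | 0.19 M |
| G | 12 mM (held) | 12 mM (held) | 12 mM (held) | 12 mM (held) |
| L | 11 mM | 11 mM | 5.5 mM | 11 mM |
| remark | run made earlier | run made earlier | run made earlier |  |
| time |  |  |  | 3.0 d |

| run | time / d | Z / % |
|---|---|---|
| beta | 0.250 | 4 |
| beta | 0.625 | 15 |
| beta | 1.67 | 35 |
| beta | 4.00 | 50 |
| eta | 0.833 | 11 |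
| eta | 1.67 | 23 |
| eta | 2.50 | 31 |
| eta | 4.00 | 28 |
| theta | 0.250 | 3 |
| theta | 0.625 | 8 |
| theta | 1.67 | 17 |
| theta | 4.00 | 30 |

(each reading ± 2 percentage points)

1. Z at 3.0 d, in percent of the E charged
2. concentration of J in solution at 3.0 d, in percent of saturation

- at the start none of J is dissolved
- on the list of suspects stand: G <-> J; E + J + L -> L + Z; L + Z -> D

I kept a ledger of E. At 4.00 d the beta run stood at 5.91 turnovers and the eta run at 7.38, both on 11 mM of L. Eta's readings went from 31% at 2.50 d to 28% at 4.00 d, a step that two readings with a scatter of 2 percentage points each can show by chance, so I read Z as slowing there, not as falling. On the suspect L + Z -> D, each L lost takes one Z with it, which is at most 3.79% of eta's E. That ledger still left 68.2% as E, so I read the slowing as a dying catalyst, not an emptied substrate.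

The flask's E lies between those two runs, so I interpolated linearly in E and got 6.46 standing turnovers, and I took this count from 4.00 d as a rough estimate for 3.0 d. The flask's books then read: Z 37.4%, D at most 5.79%, and the remainder, 56.8%, as E.

The forecast gave 39% of Z, a little above mine, and J at 87% of saturation, holding that “The stalling follows cumulative product”.

The simulation gave 38.3% of Z and J at 87.2% of saturation.

    G ⇌ J, rate k1*(csat - [J]) (kL = 0.270 /h)
    E + J + L → L + Z (k = 200 /M²/h)
    L + Z → D (k = 0.590 /M/h)

The same flask run without the conversion of L + Z into D shows the share of that step: Z at 3.0 d then reaches 59.9% instead of 38.3%, which accounts for 35% of what is missing. Against the 6.46 I carried, the flask stood at 6.62 standing turnovers, with 14.3% of its L left. The neighbouring flask charged with 0.044 M of L held 45.8% of Z at 3.0 d, which is 1.98 standing turnovers.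

The earlier runs and the new flask come from a simulation for substances that don't exist; scatter was added.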